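**Retrosynthetic overview**

1. Target 20 ⇐ carbinol 18 by a stereoconvergent 1,3-oxygen shift ([3,3], perrhenate ester). Oxygen moves from C3 to the exocyclic carbon on C4, which sets the C3=C4 geometry (C2 cis to C5) and uncovers the C4–CH2OH group.
2. 18 ⇐ acyclic C25 aldehyde/enol triflate 17 by Ni/Cr-mediated closure of the C3–C4 bond. This forms the only ring (14-membered carbocycle C1–C14), without protecting groups, at a ring bond where no olefin geometry is at stake.
3. 17 ⇐ enoate 15 by Rh/(S)-BINAP 1,4-addition of the 6-methylhepta-1,5-dien-2-yl group (from 6-methylhept-5-en-2-one), which sets C1, the only stereocentre.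
4. 15 ⇐ 1,5-dimethylcycloocta-1,5-diene: mono-ozonolysis carries the ring Z-olefin into the chain as C7=C8, Johnson–Claisen sets (E)-C11=C12 and adds C13, C14 and C1, and the methyl ketone becomes the C4 enol triflate.

Key step: step 10

Remark (numbering): C1–C14 are the ring atoms of the target (C1 = stereocentre; C3=C4 with CH2OH on C4; C7=C8 with CH3 on C8; C11=C12 with CH3 on C12). Cα is the side-chain carbon on C1.

Remark (assumption): 1,5-dimethylcycloocta-1,5-diene is taken as the pure (1Z,5Z)-1,5-isomer. Technical material containing the 1,6-isomer would be fractionated first, because that isomer gives a regioisomeric keto aldehyde.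

**Route**

Step 1
Reactants: 1 6-methylhept-5-en-2-one
Product: 2 N′-[(2E)-6-methylhept-5-en-2-ylidene]-2,4,6-tri(propan-2-yl)benzenesulfonohydrazide
Conditions: 2,4,6-triisopropylbenzenesulfonohydrazide (1.0 equiv), MeOH, cat. HCl, rt
Reagents that add atoms: 2,4,6-tri(propan-2-yl)benzenesulfonohydrazide, NNS(=O)(=O)c1c(C(C)C)cc(C(C)C)cc1C(C)C
Why: Acid-catalysed hydrazone formation should give the (E)-hydrazone with the N–N bond syn to the methyl group, the arrangement that directs the Shapiro deprotonation to CH3.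

Step 2
Reactants: 2 N′-[(2E)-6-methylhept-5-en-2-ylidene]-2,4,6-tri(propan-2-yl)benzenesulfonohydrazide
Product: 5 potassium trifluoro(6-methylhepta-1,5-dien-2-yl)borate, via alkenyllithium 3 (not isolated), via lithium alkenyl(triisopropoxy)borate 4 (not isolated)
Conditions: n-BuLi (2.1 equiv), THF, −78 → 0 °C; B(OiPr)3, −78 °C → rt; aq KHF2, rt
Reagents that add atoms: triisopropyl borate, CC(C)OB(OC(C)C)OC(C)C; potassium hydrogen difluoride, [K+].[F-].F
Why: Shapiro reaction: the hydrazone dianion formed at the methyl group loses sulfinate and N2 to give the 2-lithio-1-alkene, which is borylated and converted by KHF2 into the stable trifluoroborate; no stereocentre is formed.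

Step 3
Reactants: 6 (1Z,5Z)-1,5-dimethylcycloocta-1,5-diene
Product: 8 (4Z)-4-methyl-8-oxonon-4-enal, via mono-ozonide 7 (not isolated)
Conditions: O3 (0.9 equiv), CH2Cl2, −78 °C; Me2S, −78 °C → rt
Reagents that add atoms: ozone, [O-][O+]=O
Why: Ozonolysis with a limiting charge of ozone should cleave one of the two equivalent trisubstituted ring olefins, and the untouched olefin carries its ring-enforced Z geometry into the chain as C7=C8.

Step 4
Reactants: 8 (4Z)-4-methyl-8-oxonon-4-enal
Product: 9 (5Z)-9-hydroxy-6,10-dimethylundeca-5,10-dien-2-one (racemic at C9)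
Conditions: isopropenylmagnesium bromide (1.05 equiv), THF, −78 °C; aqueous work-up
Reagents that add atoms: isopropenylmagnesium bromide, CC(=C)[Mg]Br
Why: Grignard 1,2-addition should be much faster at the aldehyde than at the methyl ketone at −78 °C; the carbinol centre forms as a racemate and is erased in step 5.

Step 5
Reactants: 9 (5Z)-9-hydroxy-6,10-dimethylundeca-5,10-dien-2-one
Product: 11 ethyl (4E,8Z)-4,8-dimethyl-12-oxotrideca-4,8-dienoate, via mixed ketene acetal 10 (not isolated)
Conditions: MeC(OEt)3 (7 equiv), EtCO2H (0.1 equiv), 138 °C with removal of EtOH; 1 M HCl work-up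
Reagents that add atoms: triethyl orthoacetate, CC(OCC)(OCC)OCC
Why: Johnson–Claisen rearrangement through a chair transition state with the C10 chain equatorial should form C13–C14 and the (E)-C11=C12 olefin while destroying the carbinol centre; the acidic work-up returns any ketalised ketone.

Step 6
Reactants: 11 ethyl (4E,8Z)-4,8-dimethyl-12-oxotrideca-4,8-dienoate
Product: 13 ethyl (4E,8Z)-4,8-dimethyl-12-[(trifluoromethanesulfonyl)oxy]trideca-4,8,12-trienoate, via lithium enolate 12 (not isolated)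
Conditions: LDA (1.05 equiv), THF, −78 °C; N-(5-chloropyridin-2-yl)-bis(trifluoromethanesulfonimide) (1.1 equiv), −78 → −20 °C
Reagents that add atoms: N-(5-chloropyridin-2-yl)-1,1,1-trifluoro-N-(trifluoromethanesulfonyl)methanesulfonamide, O=S(=O)(N(c1ccc(Cl)cn1)S(=O)(=O)C(F)(F)F)C(F)(F)F
Why: Kinetic enolisation of the methyl ketone at CH3 (faster than at the ester α-CH2) and O-sulfonylation at low temperature should give the 2-triflyloxy-1-alkene (enol triflate formation), which masks the ketone and is the later C4 coupling handle.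

Step 7
Reactants: 13 ethyl (4E,8Z)-4,8-dimethyl-12-[(trifluoromethanesulfonyl)oxy]trideca-4,8,12-trienoate
Product: 15 ethyl (2E,6E,10Z)-6,10-dimethyl-14-[(trifluoromethanesulfonyl)oxy]pentadeca-2,6,10,14-tetraenoate, via aldehyde 14 (not isolated)
Conditions: DIBAL-H (1.1 equiv), CH2Cl2, −78 °C; then (EtO)2P(O)CH2CO2Et/NaH in THF, −78 °C → rt
Reagents that add atoms: triethyl phosphonoacetate, CCOC(=O)CP(=O)(OCC)OCC
Why: Half-reduction gives an aluminium hemiacetal that releases the aldehyde to the phosphonate anion on warming (one-pot reduction/Horner–Wadsworth–Emmons olefination), which should give the (E)-enoate while the enol triflate is inert to both reagents.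

Step 8
Reactants: 15 ethyl (2E,6E,10Z)-6,10-dimethyl-14-[(trifluoromethanesulfonyl)oxy]pentadeca-2,6,10,14-tetraenoate; 5 potassium trifluoro(6-methylhepta-1,5-dien-2-yl)borate
Product: 16 ethyl (3R,6E,10Z)-6,10-dimethyl-3-(6-methylhepta-1,5-dien-2-yl)-14-[(trifluoromethanesulfonyl)oxy]pentadeca-6,10,14-trienoate
Conditions: 5 (2.5 equiv), [Rh(cod)2]PF6 (3 mol %), (S)-BINAP (3.3 mol %), toluene/H2O 20:1, 100 °C
Reagents that add atoms: none
Why: Rhodium-catalysed asymmetric 1,4-addition of an alkenylboron reagent (Hayashi–Miyaura reaction): the alkenyl–Rh/(S)-BINAP species should bind the (E)-enoate on its α-Si face, deliver the alkenyl group to the Re face of C3 (target C1) and give the (3R)-ester after protonolysis, the sense known for (S)-BINAP with (E)-3-alkyl acrylates.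

Step 9
Reactants: 16 ethyl (3R,6E,10Z)-6,10-dimethyl-3-(6-methylhepta-1,5-dien-2-yl)-14-[(trifluoromethanesulfonyl)oxy]pentadeca-6,10,14-trienoate
Product: 17 (3R,6E,10Z)-6,10-dimethyl-3-(6-methylhepta-1,5-dien-2-yl)-14-[(trifluoromethanesulfonyl)oxy]pentadeca-6,10,14-trienal
Conditions: DIBAL-H (1.1 equiv), CH2Cl2, −78 °C; MeOH, aq Rochelle salt
Reagents that add atoms: none
Why: DIBAL-H half-reduction of the ester should stop at the aluminium hemiacetal and give the aldehyde on work-up; the stereocentre is β to the carbonyl group and cannot epimerise.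

Step 10
Reactants: 17 (3R,6E,10Z)-6,10-dimethyl-3-(6-methylhepta-1,5-dien-2-yl)-14-[(trifluoromethanesulfonyl)oxy]pentadeca-6,10,14-trienal
Product: 18 (1RS,3R,6E,10Z)-6,10-dimethyl-14-methylidene-3-(6-methylhepta-1,5-dien-2-yl)cyclotetradeca-6,10-dien-1-ol (both C1 epimers)
Conditions: CrCl2 (8 equiv), NiCl2 (0.1 equiv), DMSO/THF 3:1, rt, syringe-pump addition over 12 h to 2 mM; aq potassium serinate work-up
Reagents that add atoms: none
Why: Nozaki–Hiyama–Kishi reaction: Ni(0) inserts into the C4–OTf bond, the alkenyl group passes to Cr(III), and the alkenylchromium adds to the C3 aldehyde. The closest known reaction type is the Ni/Cr-mediated macrocyclisation of ω-formyl alkenyl halides and triflates to 10- to 16-membered carbocycles. The 14-membered ring C1–C14, the only ring of the target, is closed by this C3–C4 bond in an intramolecular 1,2-addition to the carbonyl group, at the one ring bond where no olefin geometry must be set during cyclisation. The new carbinol centre C3 is not controlled and need not be, because step 11 funnels both epimers into the same C3=C4 olefin. The step needs chemoselectivity for the aldehyde, which alkenylchromium(III) reagents show in the presence of isolated olefins and of the non-enolisable C1 centre. It also needs ring closure to outrun oligomerisation, which is secured by slow addition to high dilution and by the four sp2 units that cut the number of free rotors in the chain.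

Step 11
Reactants: 18 (1RS,3R,6E,10Z)-6,10-dimethyl-14-methylidene-3-(6-methylhepta-1,5-dien-2-yl)cyclotetradeca-6,10-dien-1-ol
Product: 20 [(1E,4R,7E,11Z)-7,11-dimethyl-4-(6-methylhepta-1,5-dien-2-yl)cyclotetradeca-1,7,11-trien-1-yl]methanol, via trimethylsilyl ether 19 (not isolated)
Conditions: Ph3SiOReO3 (5 mol %), N,O-bis(trimethylsilyl)acetamide (1.5 equiv), Et2O, 0 °C → rt; then K2CO3, MeOH
Reagents that add atoms: none
Why: Rhenium-oxo-catalysed 1,3-transposition of an allylic alcohol: the perrhenate ester should undergo a [3,3]-sigmatropic shift through a chair with C2 equatorial, so that both C3 epimers converge on the olefin with C2 trans to the new CH2O group (cis to C5), while selective silylation of the primary alcohol pulls the reversible shift to the product side.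

**Compound list**

1 | 6-methylhept-5-en-2-one | CC(=O)CCC=C(C)C | starting material
2 | N′-[(2E)-6-methylhept-5-en-2-ylidene]-2,4,6-tri(propan-2-yl)benzenesulfonohydrazide | C/C(CCC=C(C)C)=N\NS(=O)(=O)c1c(C(C)C)cc(C(C)C)cc1C(C)C | intermediate
3 | (6-methylhepta-1,5-dien-2-yl)lithium | [Li]C(=C)CCC=C(C)C | intermediate
4 | lithium (6-methylhepta-1,5-dien-2-yl)tri(propan-2-yloxy)borate | [Li+].C=C(CCC=C(C)C)[B-](OC(C)C)(OC(C)C)OC(C)C | intermediate
5 | potassium trifluoro(6-methylhepta-1,5-dien-2-yl)borate | [K+].C=C(CCC=C(C)C)[B-](F)(F)F | intermediate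
6 | (1Z,5Z)-1,5-dimethylcycloocta-1,5-diene | C/C1=C/CC/C(C)=C\CC1 | starting material
7 | (4Z)-1,5-dimethyl-9,10,11-trioxabicyclo[6.2.1]undec-4-ene | CC12CC/C=C(/C)CCC(O1)OO2 | intermediate
8 | (4Z)-4-methyl-8-oxonon-4-enal | CC(=O)CC/C=C(/C)CCC=O | intermediate
9 | (5Z)-9-hydroxy-6,10-dimethylundeca-5,10-dien-2-one | CC(=O)CC/C=C(/C)CCC(O)C(C)=C | intermediate
10 | (5Z)-9-[(1-ethoxyethenyl)oxy]-6,10-dimethylundeca-5,10-dien-2-one | C=C(OCC)OC(CC/C(C)=C\CCC(C)=O)C(C)=C | intermediate
11 | ethyl (4E,8Z)-4,8-dimethyl-12-oxotrideca-4,8-dienoate | CCOC(=O)CC/C(C)=C/CC/C(C)=C\CCC(C)=O | intermediate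
12 | lithium (5Z,9E)-13-ethoxy-6,10-dimethyl-13-oxotrideca-1,5,9-trien-2-olate | CCOC(=O)CC/C(C)=C/CC/C(C)=C\CCC(=C)O[Li] | intermediate
13 | ethyl (4E,8Z)-4,8-dimethyl-12-[(trifluoromethanesulfonyl)oxy]trideca-4,8,12-trienoate | CCOC(=O)CC/C(C)=C/CC/C(C)=C\CCC(=C)OS(=O)(=O)C(F)(F)F | intermediate
14 | (5Z,9E)-6,10-dimethyl-13-oxotrideca-1,5,9-trien-2-yl trifluoromethanesulfonate | O=CCC/C(C)=C/CC/C(C)=C\CCC(=C)OS(=O)(=O)C(F)(F)F | intermediate
15 | ethyl (2E,6E,10Z)-6,10-dimethyl-14-[(trifluoromethanesulfonyl)oxy]pentadeca-2,6,10,14-tetraenoate | CCOC(=O)/C=C/CC/C(C)=C/CC/C(C)=C\CCC(=C)OS(=O)(=O)C(F)(F)F | intermediate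
16 | ethyl (3R,6E,10Z)-6,10-dimethyl-3-(6-methylhepta-1,5-dien-2-yl)-14-[(trifluoromethanesulfonyl)oxy]pentadeca-6,10,14-trienoate | C=C(CCC=C(C)C)[C@H](CC/C(C)=C/CC/C(C)=C\CCC(=C)OS(=O)(=O)C(F)(F)F)CC(=O)OCC | intermediate
17 | (3R,6E,10Z)-6,10-dimethyl-3-(6-methylhepta-1,5-dien-2-yl)-14-[(trifluoromethanesulfonyl)oxy]pentadeca-6,10,14-trienal | C=C(CCC=C(C)C)[C@H](CC/C(C)=C/CC/C(C)=C\CCC(=C)OS(=O)(=O)C(F)(F)F)CC=O | intermediate
18 | (1RS,3R,6E,10Z)-6,10-dimethyl-14-methylidene-3-(6-methylhepta-1,5-dien-2-yl)cyclotetradeca-6,10-dien-1-ol | C=C(CCC=C(C)C)[C@H]1CC(O)C(=C)CC/C=C(/C)CC/C=C(\C)CC1 | intermediate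
19 | {[(1E,4R,7E,11Z)-7,11-dimethyl-4-(6-methylhepta-1,5-dien-2-yl)cyclotetradeca-1,7,11-trien-1-yl]methoxy}trimethylsilane | C=C(CCC=C(C)C)[C@H]1C/C=C(/CO[Si](C)(C)C)CC/C=C(/C)CC/C=C(\C)CC1 | intermediate
20 | [(1E,4R,7E,11Z)-7,11-dimethyl-4-(6-methylhepta-1,5-dien-2-yl)cyclotetradeca-1,7,11-trien-1-yl]methanol | C=C(CCC=C(C)C)[C@H]1C/C=C(/CO)CC/C=C(/C)CC/C=C(\C)CC1 | target

**Summary**

Total step count: 11 (steps 1–2 make reagent 5; steps 3–11 are the main line).
Longest linear sequence: 9 steps (steps 3–11, from 1,5-dimethylcycloocta-1,5-diene).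

**Steps most likely to fail, with fallbacks**

Step 10. Closure of a 14-membered ring is slow, so intermolecular coupling to oligomers and protonolysis of the alkenyl-nickel/chromium species may take over. The fallback closes the same C3–C4 bond by palladium-catalysed acylation; it sets out from ester 16 and comes back at carbinol 18. Pd(PPh3)4, LiCl and hexamethylditin should turn the enol triflate into ethyl (3R,6E,10Z)-6,10-dimethyl-3-(6-methylhepta-1,5-dien-2-yl)-14-(trimethylstannyl)pentadeca-6,10,14-trienoate F1. LiOH should give the acid (3R,6E,10Z)-6,10-dimethyl-3-(6-methylhepta-1,5-dien-2-yl)-14-(trimethylstannyl)pentadeca-6,10,14-trienoic acid F2. 1-Chloro-N,N,2-trimethylprop-1-en-1-amine should convert it under neutral conditions into the acid chloride (3R,6E,10Z)-6,10-dimethyl-3-(6-methylhepta-1,5-dien-2-yl)-14-(trimethylstannyl)pentadeca-6,10,14-trienoyl chloride F3. An intramolecular acyl Stille coupling (Pd2dba3, AsPh3, high dilution) should then give the macrocyclic α-methylene ketone (3R,6E,10Z)-6,10-dimethyl-14-methylidene-3-(6-methylhepta-1,5-dien-2-yl)cyclotetradeca-6,10-dien-1-one F4, and Luche reduction (NaBH4, CeCl3) should give 18 as its epimer mixture.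

Step 8. The hindered α-branched alkenylboron reagent may lose boron by protonolysis faster than it transmetalates, and facial selectivity on the acyclic enoate may be poor. The fallback sets the same centre by copper-catalysed enantioselective allylic substitution; it sets out from enoate 15 and comes back at aldehyde 17. DIBAL-H (2.2 equiv) should give the allylic alcohol (5Z,9E,13E)-15-hydroxy-6,10-dimethylpentadeca-1,5,9,13-tetraen-2-yl trifluoromethanesulfonate F5, and diethyl chlorophosphate with pyridine its phosphate (5Z,9E,13E)-15-[(diethoxyphosphoryl)oxy]-6,10-dimethylpentadeca-1,5,9,13-tetraen-2-yl trifluoromethanesulfonate F6. The boronic ester 4,4,5,5-tetramethyl-2-(6-methylhepta-1,5-dien-2-yl)-1,3,2-dioxaborolane F7 is obtained by quenching 3 (generated from 2 as in step 2) with 2-isopropoxy-4,4,5,5-tetramethyl-1,3,2-dioxaborolane. A chiral sulfonate-bearing NHC–copper catalyst with NaOMe, used as the ligand enantiomer that leads to the 13R centre, should join F6 and F7 in an anti-SN2′ sense to the 1,4-diene (5Z,9E,13R)-6,10-dimethyl-13-(6-methylhepta-1,5-dien-2-yl)pentadeca-1,5,9,14-tetraen-2-yl trifluoromethanesulfonate F8. Disiamylborane followed by NaBO3 should hydroborate only the monosubstituted vinyl group to give the alcohol (5Z,9E,13R)-15-hydroxy-6,10-dimethyl-13-(6-methylhepta-1,5-dien-2-yl)pentadeca-1,5,9-trien-2-yl trifluoromethanesulfonate F9, and Dess–Martin periodinane should give 17.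

Step 11. The oxygen shift is reversible and its equilibrium may lie on the side of the secondary alcohol. Silylation of 18 may compete with rearrangement, and reversible ionisation may erode the olefin geometry. The fallback replaces the metal-oxo shift by a cyclic SNi′ chlorination; it sets out from 18 and comes back at 20. Thionyl chloride in Et2O should give, through a six-membered chlorosulfite transition state, the rearranged primary chloride (1E,4R,7E,11Z)-1-(chloromethyl)-7,11-dimethyl-4-(6-methylhepta-1,5-dien-2-yl)cyclotetradeca-1,7,11-triene F10. KOAc in DMF should give [(1E,4R,7E,11Z)-7,11-dimethyl-4-(6-methylhepta-1,5-dien-2-yl)cyclotetradeca-1,7,11-trien-1-yl]methyl acetate F11, and K2CO3 in MeOH should give 20.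

**Further compounds**

F1 | step 10 | ethyl (3R,6E,10Z)-6,10-dimethyl-3-(6-methylhepta-1,5-dien-2-yl)-14-(trimethylstannyl)pentadeca-6,10,14-trienoate | C=C(CCC=C(C)C)[C@H](CC/C(C)=C/CC/C(C)=C\CCC(=C)[Sn](C)(C)C)CC(=O)OCC
F2 | step 10 | (3R,6E,10Z)-6,10-dimethyl-3-(6-methylhepta-1,5-dien-2-yl)-14-(trimethylstannyl)pentadeca-6,10,14-trienoic acid | C=C(CCC=C(C)C)[C@H](CC/C(C)=C/CC/C(C)=C\CCC(=C)[Sn](C)(C)C)CC(=O)O
F3 | step 10 | (3R,6E,10Z)-6,10-dimethyl-3-(6-methylhepta-1,5-dien-2-yl)-14-(trimethylstannyl)pentadeca-6,10,14-trienoyl chloride | C=C(CCC=C(C)C)[C@H](CC/C(C)=C/CC/C(C)=C\CCC(=C)[Sn](C)(C)C)CC(=O)Cl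
F4 | step 10 | (3R,6E,10Z)-6,10-dimethyl-14-methylidene-3-(6-methylhepta-1,5-dien-2-yl)cyclotetradeca-6,10-dien-1-one | C=C(CCC=C(C)C)[C@H]1CC(=O)C(=C)CC/C=C(/C)CC/C=C(\C)CC1
F5 | step 8 | (5Z,9E,13E)-15-hydroxy-6,10-dimethylpentadeca-1,5,9,13-tetraen-2-yl trifluoromethanesulfonate | OC/C=C/CC/C(C)=C/CC/C(C)=C\CCC(=C)OS(=O)(=O)C(F)(F)F
F6 | step 8 | (5Z,9E,13E)-15-[(diethoxyphosphoryl)oxy]-6,10-dimethylpentadeca-1,5,9,13-tetraen-2-yl trifluoromethanesulfonate | CCOP(=O)(OCC)OC/C=C/CC/C(C)=C/CC/C(C)=C\CCC(=C)OS(=O)(=O)C(F)(F)F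
F7 | step 8 | 4,4,5,5-tetramethyl-2-(6-methylhepta-1,5-dien-2-yl)-1,3,2-dioxaborolane | C=C(CCC=C(C)C)B1OC(C)(C)C(C)(C)O1
F8 | step 8 | (5Z,9E,13R)-6,10-dimethyl-13-(6-methylhepta-1,5-dien-2-yl)pentadeca-1,5,9,14-tetraen-2-yl trifluoromethanesulfonate | C=C(CCC=C(C)C)[C@H](CC/C(C)=C/CC/C(C)=C\CCC(=C)OS(=O)(=O)C(F)(F)F)C=C
F9 | step 8 | (5Z,9E,13R)-15-hydroxy-6,10-dimethyl-13-(6-methylhepta-1,5-dien-2-yl)pentadeca-1,5,9-trien-2-yl trifluoromethanesulfonate | C=C(CCC=C(C)C)[C@H](CC/C(C)=C/CC/C(C)=C\CCC(=C)OS(=O)(=O)C(F)(F)F)CCO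
F10 | step 11 | (1E,4R,7E,11Z)-1-(chloromethyl)-7,11-dimethyl-4-(6-methylhepta-1,5-dien-2-yl)cyclotetradeca-1,7,11-triene | C=C(CCC=C(C)C)[C@H]1C/C=C(/CCl)CC/C=C(/C)CC/C=C(\C)CC1
F11 | step 11 | [(1E,4R,7E,11Z)-7,11-dimethyl-4-(6-methylhepta-1,5-dien-2-yl)cyclotetradeca-1,7,11-trien-1-yl]methyl acetate | C=C(CCC=C(C)C)[C@H]1C/C=C(/COC(C)=O)CC/C=C(/C)CC/C=C(\C)CC1
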